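**Assumption:** (S)-5-(hydroxymethyl)furan-2(5H)-one and (1R,5S)-(+)-nopinone are taken as commercially available single enantiomers.

## Retrosynthetic overview

1. The target is the acetate of a β-hydroxy ketone. Rings C/D (the bicyclo[3.2.1]octenone) close last by an intramolecular aldol between the α′-carbon of a cyclohexenone and a 1-formylvinyl group on its γ-carbon.
2. The aldol precursor comes from α′-alkylation of a 4-substituted cyclohex-2-enone with a lactone primary triflate; this bond (bridgehead carbon to CH2 linker) joins the two halves.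
3. The cyclohexenone half comes from (+)-nopinone by cyclobutane opening, dehydrogenation and allylic oxidation. Its single stereocentre later controls both new centres of the bicycle.
4. The lactone half comes from (S)-5-(hydroxymethyl)butenolide by conjugate addition, two enolate alkylations, ring-closing metathesis and Mukaiyama hydration.
5. Order of ring formation: lactone (bought), ring A (metathesis); ring C (from nopinone), ring D (aldol).

## Route

**Lactone half (steps 1–8)**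

Step 1
Reactants: 1 (S)-5-(hydroxymethyl)furan-2(5H)-one
Product: 2 (S)-5-{[(tert-butyldiphenylsilyl)oxy]methyl}furan-2(5H)-one
Conditions: TBDPSCl, imidazole, CH2Cl2, 0 °C → rt
Reagents that add atoms: tert-butyl(chloro)diphenylsilane, CC(C)(C)[Si](Cl)(c1ccccc1)c1ccccc1
Why: Silylation of the primary alcohol gives a bulky ether that blocks one face of the butenolide for the next step; no stereocentre is touched.

Step 2
Reactants: 2 (S)-5-{[(tert-butyldiphenylsilyl)oxy]methyl}furan-2(5H)-one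
Product: 3 (4R,5S)-5-{[(tert-butyldiphenylsilyl)oxy]methyl}-4-(prop-1-en-2-yl)dihydrofuran-2(3H)-one
Conditions: CH2=C(CH3)MgBr, CuBr·SMe2 (10 mol %), THF, −78 → −40 °C; aq. NH4Cl
Reagents that add atoms: isopropenylmagnesium bromide, CC(=C)[Mg]Br
Why: Copper-catalysed conjugate (1,4-) addition of the Grignard reagent occurs anti to the silyloxymethyl group, so the new centre is set trans to the existing one.

Step 3
Reactants: 3 (4R,5S)-5-{[(tert-butyldiphenylsilyl)oxy]methyl}-4-(prop-1-en-2-yl)dihydrofuran-2(3H)-one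
Product: 5 (3S,4R,5S)-3-(but-3-en-1-yl)-5-{[(tert-butyldiphenylsilyl)oxy]methyl}-4-(prop-1-en-2-yl)dihydrofuran-2(3H)-one, via lithium enolate 4 (not isolated)
Conditions: LiN(i-Pr)2, THF, −78 °C; 4-iodobut-1-ene, HMPA, −78 → −20 °C
Reagents that add atoms: 4-iodobut-1-ene, C=CCCI
Why: SN2 alkylation of the lactone enolate takes place anti to the neighbouring isopropenyl group; this centre is flattened again in step 4, so its configuration does not matter.

Step 4
Reactants: 5 (3S,4R,5S)-3-(but-3-en-1-yl)-5-{[(tert-butyldiphenylsilyl)oxy]methyl}-4-(prop-1-en-2-yl)dihydrofuran-2(3H)-one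
Product: 7 (3R,4S,5S)-3-(but-3-en-1-yl)-5-{[(tert-butyldiphenylsilyl)oxy]methyl}-3-methyl-4-(prop-1-en-2-yl)dihydrofuran-2(3H)-one, via lithium enolate 6 (not isolated)
Conditions: LiN(i-Pr)2, THF, −78 °C; MeI, −78 → 0 °C
Reagents that add atoms: iodomethane, CI
Why: A second enolate alkylation builds the quaternary carbon; iodomethane enters anti to the adjacent isopropenyl group (1,2-induction), leaving the butenyl chain cis to it as ring closure requires.

Step 5
Reactants: 7 (3R,4S,5S)-3-(but-3-en-1-yl)-5-{[(tert-butyldiphenylsilyl)oxy]methyl}-3-methyl-4-(prop-1-en-2-yl)dihydrofuran-2(3H)-one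
Product: 8 (3S,3aS,7aR)-3-{[(tert-butyldiphenylsilyl)oxy]methyl}-4,7a-dimethyl-3a,6,7,7a-tetrahydroisobenzofuran-1(3H)-one
Conditions: second-generation Grubbs catalyst RuCl2(=CHPh)(H2IMes)(PCy3) (5 mol %), CH2Cl2, 40 °C
Reagents that add atoms: none
Why: Ring-closing metathesis of the cis-disposed butenyl and isopropenyl arms closes ring A as a cis-fused cyclohexene with a trisubstituted alkene, driven by loss of ethene; no new stereocentre.

Step 6
Reactants: 8 (3S,3aS,7aR)-3-{[(tert-butyldiphenylsilyl)oxy]methyl}-4,7a-dimethyl-3a,6,7,7a-tetrahydroisobenzofuran-1(3H)-one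
Product: 10 (3S,3aS,4R,7aR)-3-{[(tert-butyldiphenylsilyl)oxy]methyl}-4-hydroxy-4,7a-dimethylhexahydroisobenzofuran-1(3H)-one, via tertiary hydroperoxide 9 (not isolated)
Conditions: Co(acac)2 (20 mol %), PhSiH3, O2 (1 atm), i-PrOH, rt; then PPh3
Reagents that add atoms: dioxygen, O=O
Why: Mukaiyama hydration (cobalt hydride hydrogen-atom transfer, Markovnikov) gives a tertiary radical that should trap O2 on the convex face, anti to the fused lactone and its axial carbonyl carbon, placing the hydroxyl trans to the lactone; PPh3 reduces the hydroperoxide.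

Step 7
Reactants: 10 (3S,3aS,4R,7aR)-3-{[(tert-butyldiphenylsilyl)oxy]methyl}-4-hydroxy-4,7a-dimethylhexahydroisobenzofuran-1(3H)-one
Product: 11 (3S,3aS,4R,7aR)-4-hydroxy-3-(hydroxymethyl)-4,7a-dimethylhexahydroisobenzofuran-1(3H)-one
Conditions: Bu4NF, AcOH, THF, 0 °C → rt
Reagents that add atoms: none
Why: Buffered fluoride desilylation frees the primary alcohol; the γ-lactone is favoured over the δ-lactone, so no acyl migration is expected.

Step 8
Reactants: 11 (3S,3aS,4R,7aR)-4-hydroxy-3-(hydroxymethyl)-4,7a-dimethylhexahydroisobenzofuran-1(3H)-one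
Product: 13 [(3S,3aS,4R,7aR)-4,7a-dimethyl-1-oxo-4-[(trimethylsilyl)oxy]octahydroisobenzofuran-3-yl]methyl trifluoromethanesulfonate, via hydroxy triflate 12 (not isolated)
Conditions: Tf2O, 2,6-lutidine, CH2Cl2, −78 °C; then Me3SiOTf, −78 → 0 °C; used crude
Reagents that add atoms: trifluoromethanesulfonic anhydride, O=S(=O)(OS(=O)(=O)C(F)(F)F)C(F)(F)F; trimethylsilyl trifluoromethanesulfonate, C[Si](C)(C)OS(=O)(=O)C(F)(F)F
Why: Sulfonylation is selective for the primary over the hindered tertiary alcohol at −78 °C, and the tertiary alcohol is then capped by silylation in the same flask so that it cannot act as a proton shuttle during the enolate alkylation.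

**Cyclohexenone half (steps 9–12)**

Step 9
Reactants: 14 (1R,5S)-6,6-dimethylbicyclo[3.1.1]heptan-2-one ((+)-nopinone)
Product: 15 (S)-4-(prop-1-en-2-yl)cyclohex-1-en-1-yl acetate
Conditions: Ac2O, BF3·OEt2, Zn(OAc)2, rt
Reagents that add atoms: acetic anhydride, CC(=O)OC(C)=O
Why: Lewis-acid cyclobutane fragmentation breaks the bond between the α-bridgehead and the CMe2 carbon; the tertiary cation loses a proton to give the isopropenyl group, the enol is trapped as its acetate, and the other bridgehead survives as the single stereocentre.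

Step 10
Reactants: 15 (S)-4-(prop-1-en-2-yl)cyclohex-1-en-1-yl acetate
Product: 16 (S)-4-(prop-1-en-2-yl)cyclohex-2-en-1-one
Conditions: Pd(OAc)2 (5 mol %), Bu3SnOMe (20 mol %), allyl methyl carbonate, MeCN, reflux
Reagents that add atoms: none
Why: Tsuji (Saegusa-type) dehydrogenation: the enol acetate becomes a tin and then a palladium enolate, and β-hydride elimination places the new alkene next to the stereocentre without touching it.

Step 11
Reactants: 16 (S)-4-(prop-1-en-2-yl)cyclohex-2-en-1-one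
Product: 17 (S)-4-(3-hydroxyprop-1-en-2-yl)cyclohex-2-en-1-one
Conditions: SeO2 (cat.), t-BuOOH, CH2Cl2, rt
Reagents that add atoms: tert-butyl hydroperoxide, CC(C)(C)OO
Why: Riley allylic oxidation (ene reaction then [2,3]-sigmatropic shift) hydroxylates the isopropenyl methyl in preference to the ring methine (CH3 > CH), leaving the stereocentre intact.

Step 12
Reactants: 17 (S)-4-(3-hydroxyprop-1-en-2-yl)cyclohex-2-en-1-one
Product: 18 (S)-4-{3-[(tert-butyldimethylsilyl)oxy]prop-1-en-2-yl}cyclohex-2-en-1-one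
Conditions: TBSCl, imidazole, CH2Cl2, rt
Reagents that add atoms: tert-butyl(chloro)dimethylsilane, CC(C)(C)[Si](C)(C)Cl
Why: Silylation masks the future aldehyde carbon as a base-stable ether for the enolate step.

**Union and endgame (steps 13–17)**

Step 13
Reactants: 18 (S)-4-{3-[(tert-butyldimethylsilyl)oxy]prop-1-en-2-yl}cyclohex-2-en-1-one; 13 [(3S,3aS,4R,7aR)-4,7a-dimethyl-1-oxo-4-[(trimethylsilyl)oxy]octahydroisobenzofuran-3-yl]methyl trifluoromethanesulfonate
Product: 20 (4S)-4-{3-[(tert-butyldimethylsilyl)oxy]prop-1-en-2-yl}-6-{[(3R,3aS,4R,7aR)-4,7a-dimethyl-1-oxo-4-[(trimethylsilyl)oxy]octahydroisobenzofuran-3-yl]methyl}cyclohex-2-en-1-one (both C6 epimers), via lithium dienolate 19 (not isolated)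
Conditions: 18, LiN(i-Pr)2 (1.05 equiv), THF, −78 °C; then 13, −78 → −30 °C
Reagents that add atoms: none
Why: Kinetic α′-deprotonation gives the cross-conjugated dienolate, which is C-alkylated (SN2) by the reactive primary triflate; the γ-stereocentre is untouched and the new α′-centre is an irrelevant epimer mixture because it is enolised again in step 16.

Step 14
Reactants: 20 (4S)-4-{3-[(tert-butyldimethylsilyl)oxy]prop-1-en-2-yl}-6-{[(3R,3aS,4R,7aR)-4,7a-dimethyl-1-oxo-4-[(trimethylsilyl)oxy]octahydroisobenzofuran-3-yl]methyl}cyclohex-2-en-1-one (both C6 epimers)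
Product: 21 (4S)-4-(3-hydroxyprop-1-en-2-yl)-6-{[(3R,3aS,4R,7aR)-4-hydroxy-4,7a-dimethyl-1-oxooctahydroisobenzofuran-3-yl]methyl}cyclohex-2-en-1-one (both C6 epimers)
Conditions: HF·pyridine, pyridine, THF, 0 °C → rt
Reagents that add atoms: none
Why: Mildly acidic fluoride desilylation removes both silyl ethers without enolising the enone, so the γ-stereocentre stays intact.

Step 15
Reactants: 21 (4S)-4-(3-hydroxyprop-1-en-2-yl)-6-{[(3R,3aS,4R,7aR)-4-hydroxy-4,7a-dimethyl-1-oxooctahydroisobenzofuran-3-yl]methyl}cyclohex-2-en-1-one (both C6 epimers)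
Product: 22 2-[(1S)-5-{[(3R,3aS,4R,7aR)-4-hydroxy-4,7a-dimethyl-1-oxooctahydroisobenzofuran-3-yl]methyl}-4-oxocyclohex-2-en-1-yl]prop-2-enal (both C5 epimers)
Conditions: MnO2, CH2Cl2, rt; used at once
Reagents that add atoms: none
Why: MnO2 oxidises only the allylic primary alcohol, under neutral conditions that neither touch the tertiary alcohol nor isomerise the sensitive γ-substituted enone.

Step 16
Reactants: 22 2-[(1S)-5-{[(3R,3aS,4R,7aR)-4-hydroxy-4,7a-dimethyl-1-oxooctahydroisobenzofuran-3-yl]methyl}-4-oxocyclohex-2-en-1-yl]prop-2-enal (both C5 epimers)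
Product: 24 (1R,5S,7R)-7-hydroxy-1-{[(3R,3aS,4R,7aR)-4-hydroxy-4,7a-dimethyl-1-oxooctahydroisobenzofuran-3-yl]methyl}-6-methylidenebicyclo[3.2.1]oct-3-en-2-one, via dilithium enolate 23 (not isolated)
Conditions: lithium 2,2,6,6-tetramethylpiperidide (2.2 equiv), THF, −78 °C; AcOH, −78 °C
Reagents that add atoms: none
Why: Intramolecular aldol addition (5-exo): the aldehyde is tethered to the ring stereocentre, so the enolate is attacked on one face only and the quaternary bridgehead is fixed. The closed lithium-chelated Zimmerman–Traxler transition state holds the aldehyde oxygen next to the enolate oxygen, so the new hydroxyl ends up syn to the ketone bridge (7R).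

Step 17
Reactants: 24 (1R,5S,7R)-7-hydroxy-1-{[(3R,3aS,4R,7aR)-4-hydroxy-4,7a-dimethyl-1-oxooctahydroisobenzofuran-3-yl]methyl}-6-methylidenebicyclo[3.2.1]oct-3-en-2-one
Product: 25 (1R,5S,7R)-7-acetoxy-1-{[(3R,3aS,4R,7aR)-4-hydroxy-4,7a-dimethyl-1-oxooctahydroisobenzofuran-3-yl]methyl}-6-methylidenebicyclo[3.2.1]oct-3-en-2-one (CNP0172716.1)
Conditions: Ac2O, pyridine, DMAP (cat.), CH2Cl2, 0 °C
Reagents that add atoms: acetic anhydride, CC(=O)OC(C)=O
Why: DMAP-catalysed acylation esterifies the secondary alcohol and leaves the tertiary alcohol free; the acetate also blocks retro-aldol opening, and no stereocentre changes.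

## Compound list

1 | (S)-5-(hydroxymethyl)furan-2(5H)-one | OC[C@H]1OC(=O)C=C1 | starting material
2 | (S)-5-{[(tert-butyldiphenylsilyl)oxy]methyl}furan-2(5H)-one | CC(C)(C)[Si](c1ccccc1)(c1ccccc1)OC[C@H]1OC(=O)C=C1 | intermediate
3 | (4R,5S)-5-{[(tert-butyldiphenylsilyl)oxy]methyl}-4-(prop-1-en-2-yl)dihydrofuran-2(3H)-one | CC(C)(C)[Si](c1ccccc1)(c1ccccc1)OC[C@H]1OC(=O)C[C@@H]1C(C)=C | intermediate
4 | lithium enolate of 3 | CC(C)(C)[Si](c1ccccc1)(c1ccccc1)OC[C@H]1OC(O[Li])=C[C@@H]1C(C)=C | intermediate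
5 | (3S,4R,5S)-3-(but-3-en-1-yl)-5-{[(tert-butyldiphenylsilyl)oxy]methyl}-4-(prop-1-en-2-yl)dihydrofuran-2(3H)-one | CC(C)(C)[Si](c1ccccc1)(c1ccccc1)OC[C@H]1OC(=O)[C@@H](CCC=C)[C@@H]1C(C)=C | intermediate
6 | lithium enolate of 5 | CC(C)(C)[Si](c1ccccc1)(c1ccccc1)OC[C@H]1OC(O[Li])=C(CCC=C)[C@@H]1C(C)=C | intermediate
7 | (3R,4S,5S)-3-(but-3-en-1-yl)-5-{[(tert-butyldiphenylsilyl)oxy]methyl}-3-methyl-4-(prop-1-en-2-yl)dihydrofuran-2(3H)-one | CC(C)(C)[Si](c1ccccc1)(c1ccccc1)OC[C@H]1OC(=O)[C@](C)(CCC=C)[C@@H]1C(C)=C | intermediate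
8 | (3S,3aS,7aR)-3-{[(tert-butyldiphenylsilyl)oxy]methyl}-4,7a-dimethyl-3a,6,7,7a-tetrahydroisobenzofuran-1(3H)-one | CC(C)(C)[Si](c1ccccc1)(c1ccccc1)OC[C@H]1OC(=O)[C@]2(C)CCC=C(C)[C@H]12 | intermediate
9 | (3S,3aS,4R,7aR)-3-{[(tert-butyldiphenylsilyl)oxy]methyl}-4-hydroperoxy-4,7a-dimethylhexahydroisobenzofuran-1(3H)-one | CC(C)(C)[Si](c1ccccc1)(c1ccccc1)OC[C@H]1OC(=O)[C@]2(C)CCC[C@@](C)(OO)[C@H]12 | intermediate
10 | (3S,3aS,4R,7aR)-3-{[(tert-butyldiphenylsilyl)oxy]methyl}-4-hydroxy-4,7a-dimethylhexahydroisobenzofuran-1(3H)-one | CC(C)(C)[Si](c1ccccc1)(c1ccccc1)OC[C@H]1OC(=O)[C@]2(C)CCC[C@@](C)(O)[C@H]12 | intermediate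
11 | (3S,3aS,4R,7aR)-4-hydroxy-3-(hydroxymethyl)-4,7a-dimethylhexahydroisobenzofuran-1(3H)-one | OC[C@H]1OC(=O)[C@]2(C)CCC[C@@](C)(O)[C@H]12 | intermediate
12 | [(3S,3aS,4R,7aR)-4-hydroxy-4,7a-dimethyl-1-oxooctahydroisobenzofuran-3-yl]methyl trifluoromethanesulfonate | O=S(=O)(OC[C@H]1OC(=O)[C@]2(C)CCC[C@@](C)(O)[C@H]12)C(F)(F)F | intermediate
13 | [(3S,3aS,4R,7aR)-4,7a-dimethyl-1-oxo-4-[(trimethylsilyl)oxy]octahydroisobenzofuran-3-yl]methyl trifluoromethanesulfonate | O=S(=O)(OC[C@H]1OC(=O)[C@]2(C)CCC[C@@](C)(O[Si](C)(C)C)[C@H]12)C(F)(F)F | intermediate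
14 | (1R,5S)-6,6-dimethylbicyclo[3.1.1]heptan-2-one ((+)-nopinone) | CC1(C)[C@H]2CCC(=O)[C@@H]1C2 | starting material
15 | (S)-4-(prop-1-en-2-yl)cyclohex-1-en-1-yl acetate | CC(=C)[C@H]1CCC(OC(C)=O)=CC1 | intermediate
16 | (S)-4-(prop-1-en-2-yl)cyclohex-2-en-1-one | CC(=C)[C@H]1CCC(=O)C=C1 | intermediate
17 | (S)-4-(3-hydroxyprop-1-en-2-yl)cyclohex-2-en-1-one | OCC(=C)[C@H]1CCC(=O)C=C1 | intermediate
18 | (S)-4-{3-[(tert-butyldimethylsilyl)oxy]prop-1-en-2-yl}cyclohex-2-en-1-one | CC(C)(C)[Si](C)(C)OCC(=C)[C@H]1CCC(=O)C=C1 | intermediate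
19 | lithium (S)-4-{3-[(tert-butyldimethylsilyl)oxy]prop-1-en-2-yl}cyclohexa-1,5-dien-1-olate | CC(C)(C)[Si](C)(C)OCC(=C)[C@H]1CC=C(O[Li])C=C1 | intermediate
20 | (4S)-4-{3-[(tert-butyldimethylsilyl)oxy]prop-1-en-2-yl}-6-{[(3R,3aS,4R,7aR)-4,7a-dimethyl-1-oxo-4-[(trimethylsilyl)oxy]octahydroisobenzofuran-3-yl]methyl}cyclohex-2-en-1-one (both C6 epimers) | CC(C)(C)[Si](C)(C)OCC(=C)[C@H]1CC(C[C@H]2OC(=O)[C@]3(C)CCC[C@@](C)(O[Si](C)(C)C)[C@H]23)C(=O)C=C1 | intermediate
21 | (4S)-4-(3-hydroxyprop-1-en-2-yl)-6-{[(3R,3aS,4R,7aR)-4-hydroxy-4,7a-dimethyl-1-oxooctahydroisobenzofuran-3-yl]methyl}cyclohex-2-en-1-one (both C6 epimers) | OCC(=C)[C@H]1CC(C[C@H]2OC(=O)[C@]3(C)CCC[C@@](C)(O)[C@H]23)C(=O)C=C1 | intermediate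
22 | 2-[(1S)-5-{[(3R,3aS,4R,7aR)-4-hydroxy-4,7a-dimethyl-1-oxooctahydroisobenzofuran-3-yl]methyl}-4-oxocyclohex-2-en-1-yl]prop-2-enal (both C5 epimers) | O=CC(=C)[C@H]1CC(C[C@H]2OC(=O)[C@]3(C)CCC[C@@](C)(O)[C@H]23)C(=O)C=C1 | intermediate
23 | dilithium salt of 22 (α′-enolate and tertiary alkoxide) | O=CC(=C)[C@H]1CC(C[C@H]2OC(=O)[C@]3(C)CCC[C@@](C)(O[Li])[C@H]23)=C(O[Li])C=C1 | intermediate
24 | (1R,5S,7R)-7-hydroxy-1-{[(3R,3aS,4R,7aR)-4-hydroxy-4,7a-dimethyl-1-oxooctahydroisobenzofuran-3-yl]methyl}-6-methylidenebicyclo[3.2.1]oct-3-en-2-one | C=C1[C@@H]2C=CC(=O)[C@@](C[C@H]3OC(=O)[C@]4(C)CCC[C@@](C)(O)[C@H]34)(C2)[C@@H]1O | intermediate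
25 | (1R,5S,7R)-7-acetoxy-1-{[(3R,3aS,4R,7aR)-4-hydroxy-4,7a-dimethyl-1-oxooctahydroisobenzofuran-3-yl]methyl}-6-methylidenebicyclo[3.2.1]oct-3-en-2-one (CNP0172716.1) | C=C1[C@@H]2C=CC(=O)[C@@](C[C@H]3OC(=O)[C@]4(C)CCC[C@@](C)(O)[C@H]34)(C2)[C@@H]1OC(C)=O | target

## Step count and risks

Total: 17 steps. Longest linear sequence: 13 steps (steps 1–8, then 13–17); the cyclohexenone half (steps 9–12) is made in parallel.

The three steps most likely to fail:

**Step 6 (Mukaiyama hydration).** Oxygen trapping of the tertiary radical is fast and may show only modest facial selectivity, and the wrong epimer cannot be corrected later. The fallback sets out from 8 and comes back at 10. Epoxidation of 8 with m-CPBA (NaHCO3, CH2Cl2) on the convex face gives the epoxide F1. PhSeNa, made from (PhSe)2 and NaBH4 in EtOH, opens it by SN2 attack at the secondary carbon to give the hydroxy selenide F2, whose tertiary C–O bond keeps the configuration set by the peracid. Bu3SnH with AIBN in benzene at 80 °C then removes selenium to give 10. The C–O bond is thus made by a concerted, sterically governed epoxidation and not by radical trapping.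

**Step 13 (fragment union).** The β-branched, β-oxygenated triflate may react slowly, eliminate, or give O-alkylation with the lithium dienolate. The fallback sets out from 18 and comes back at 20. Condensation of 18 with Me2NNH2 (cat. AcOH, EtOH) gives the dimethylhydrazone F3. LiN(i-Pr)2 at −78 °C metalates it at the α′-position to the aza-enolate F4, a much stronger carbon nucleophile with no oxygen to alkylate. Reaction with 13 gives the alkylated hydrazone F5, and buffered aqueous CuCl2 (pH 7, THF) hydrolyses it back to ketone 20.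

**Step 16 (aldol ring closure).** The strong amide base can attack the free aldehyde, and any γ-deprotonation would scramble the only controlling stereocentre. The fallback sets out from 20 and comes back at 24. Kinetic enolisation of 20 with LiN(i-Pr)2 at −78 °C gives the lithium dienolate F6, which is quenched with N-bromosuccinimide to the tertiary α′-bromo ketone F7. HF·pyridine gives the bromo diol F8 and MnO2 gives the bromo keto enal F9. SmI2 in THF at −78 °C then cleaves the C–Br bond to a trivalent samarium enolate, formed regiospecifically and without base, which closes onto the aldehyde through the same chelate (intramolecular Reformatsky-type aldol) to give 24.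

## Further compounds

F1 | step 6 | 4,5-epoxide of 8 with the oxirane oxygen anti to the lactone ring | CC(C)(C)[Si](c1ccccc1)(c1ccccc1)OC[C@H]1OC(=O)[C@]2(C)CC[C@H]3O[C@@]3(C)[C@H]12
F2 | step 6 | 5-(phenylselanyl) derivative of 10 with selenium trans to the tertiary hydroxyl | CC(C)(C)[Si](c1ccccc1)(c1ccccc1)OC[C@H]1OC(=O)[C@]2(C)CC[C@H]([Se]c3ccccc3)[C@@](C)(O)[C@H]12
F3 | step 13 | N,N-dimethylhydrazone of 18 | CC(C)(C)[Si](C)(C)OCC(=C)[C@H]1CCC(=NN(C)C)C=C1
F4 | step 13 | α′-lithiated N,N-dimethylhydrazone of 18 (aza-enolate) | CC(C)(C)[Si](C)(C)OCC(=C)[C@H]1CC=C(N([Li])N(C)C)C=C1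
F5 | step 13 | N,N-dimethylhydrazone of 20 | CC(C)(C)[Si](C)(C)OCC(=C)[C@H]1CC(C[C@H]2OC(=O)[C@]3(C)CCC[C@@](C)(O[Si](C)(C)C)[C@H]23)C(=NN(C)C)C=C1
F6 | step 16 | lithium dienolate of 20 | CC(C)(C)[Si](C)(C)OCC(=C)[C@H]1CC(C[C@H]2OC(=O)[C@]3(C)CCC[C@@](C)(O[Si](C)(C)C)[C@H]23)=C(O[Li])C=C1
F7 | step 16 | 6-bromo derivative of 20 (tertiary α′-bromo ketone; both epimers) | CC(C)(C)[Si](C)(C)OCC(=C)[C@H]1CC(Br)(C[C@H]2OC(=O)[C@]3(C)CCC[C@@](C)(O[Si](C)(C)C)[C@H]23)C(=O)C=C1
F8 | step 16 | 6-bromo derivative of 21 (both epimers) | OCC(=C)[C@H]1CC(Br)(C[C@H]2OC(=O)[C@]3(C)CCC[C@@](C)(O)[C@H]23)C(=O)C=C1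
F9 | step 16 | α′-bromo derivative of 22 (both epimers) | O=CC(=C)[C@H]1CC(Br)(C[C@H]2OC(=O)[C@]3(C)CCC[C@@](C)(O)[C@H]23)C(=O)C=C1
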